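## The problem

The target 26 is a hexacyclic spiro-biflavonoid. Its 5,7-dihydroxy-3-hydroxychroman-4-one (benzo ring A, pyranone ring B) has C2 as a spiro carbon that is also C4 of a cyclohexa-2,5-dienone (ring D). A dihydrofuran (ring C) is fused across the chromanone C3–C2 bond and across the bond from the spiro carbon to one dienone β-carbon; its other atoms are an oxygen on that β-carbon and an OCH(4-hydroxyphenyl) carbon on chromanone C3. The second enone arm of ring D carries a dihydropyran (ring E: O on the β-carbon, CH2 on the α-carbon) with a cis 2-(4-hydroxyphenyl)-3-hydroxy pair. Of the five stereocentres, three are contiguous in the core (furan CH(Ar) S, carbinol C3 R, spiro carbon S), and the carbinol and spiro carbons are adjacent and fully substituted. Within the core the carbinol centre can control the other two, because cis fusion of rings B and C fixes the spiro carbon and the aryl group prefers the convex face; the (2S,3S) pair of ring E is too remote to be induced and must arrive in an enantiopure building block. Rough treatment is excluded by several features: both OCH(Ar) carbons are para-oxygenated benzylic ethers of vinylogous acids (ionisation by acid, hydrogenolysis); the alkoxide of the tertiary α-ketol can fragment with aromatisation of ring D; a chromanone that still has H at C3 can lose its C2 aryloxide by β-elimination; and the dienone can be reduced. The key step rests on three facts: the carbinol carbon is the α-carbon of the ring B ketone, the furan CH(Ar) carbon is at the aldehyde oxidation level, and the furan oxygen sits on an enone β-carbon, while ring D before furan closure has two identical methoxy enone arms, so the spiro carbon becomes stereogenic only when the furan closes.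

## Retrosynthesis

**26 from 25.** No skeletal bond is cut. The four phenols and the ring E hydroxyl are carried as benzyl ethers in 25 and freed together by hydrogenolysis; the tertiary carbinol stays free throughout. Benzyl ethers survive amide bases, zinc alkoxides, dilute acid and fluoride, and their neutral removal at the end avoids both base (α-ketol fragmentation) and acid (benzylic ionisation).

**25 from 23.** The ring E bond from oxygen to the dienone β-carbon is cut, leaving the hydroxy enol 24, which is formed by desilylation of 23. The alternative cut at the O–CH(Ar) bond would need a substitution at a para-alkoxybenzylic carbon, with loss of stereochemical control. The chosen closure is a cyclodehydration (vinylogous esterification) that never breaks a bond at the benzylic carbon, so the syn arrangement of the side chain becomes the cis ring E pair.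

**23 from 14 and 21.** The bond from the ring D α-carbon to the ring E CH2 is cut, giving the vinylogous acid 14 and the aldehyde 21. Reductive alkylation of a cyclic 1,3-dione-type carbon with an aldehyde is reliable and joins two finished halves. Cinnamylation of 14 followed by dihydroxylation was weighed and rejected, because it would put a reagent-controlled oxidation late on the full core and would need a double inversion to reach the cis series. 14 comes from 13 by hydrolysis of the remaining methyl vinylogous ester.

**21 from 17 and 11.** The C2–C3 bond of the side chain is cut by a syn glycolate aldol; 17 comes from oxazolidinone 15 and acid chloride 16. A cinnamate dihydroxylation would give the same syn diol, but the aldol delivers the two oxygens already differentiated (benzyl on C2, free on C3), which the ring E closure requires. The adduct 18 is carried through Weinreb amide 19 and silyl ether 20 to 21.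

**13 from 10 and 11 (key disconnection).** The carbinol–CH(Ar) C–C bond and the furan O–C(β) bond are cut. This removes ring C and all three core stereocentres at once and leaves the racemic spiro chromanone 10 with one labile centre and a symmetric dienone, plus the commercial aldehyde 11. The forward reaction must add the enediolate of 10 to 11 on one face and let the new alkoxide displace methoxide from the cis enone arm.

**10 from 6 and 7.** The chromanone C3–C2 bond (enolate addition to a quinone carbonyl) and the aryl–O bond (SNAr of fluoride) are cut; 10 is freed from its silyl ether 9. Ring D is thereby bought in its final oxidation state as quinone 7. The forward step needs 1,2-addition at the carbonyl flanked by the two methoxy-bearing carbons and ring closure before the aldolate reverts.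

**6 from 1 and 2.** The two benzyl ethers come from twofold SNAr on trifluoroacetophenone 1 by the alkoxide of 2, which consumes two equivalents of 2 and gives 3. The α-oxygen comes from Rubottom oxidation of silyl enol ether 4. A triisopropylsilyl group is chosen because it must not migrate to the neighbouring alkoxide in the ring-forming step.

## Roads not taken

Alternative 1: Ring A is attached last. Both bonds from ring A to the rest (aryl–O and aryl–carbonyl) are cut, giving 3,5-bis(benzyloxy)benzyne A2 and a quinol methyl ester A3 that already holds rings C, D, E and all five stereocentres. In the forward step the quinol alkoxide adds to the aryne carbon remote from the flanking benzyloxy group and the aryl anion acylates on the neighbouring ester, closing ring B to the hexa-O-benzyl target A1.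
- Merits: the chromanone is formed in one operation under fluoride conditions, the regiochemistry of a 3-alkoxyaryne is predictable, no deactivated fluoroarene has to undergo SNAr, and no chromanone with H at C3 ever exists.
- Weak points: A3 contains the two adjacent fully substituted carbons and the furan CH(Ar) centre without a ketone to enolise, so the stereochemical problem is only moved. Its hindered tertiary alkoxide is a poor aryne partner and can fragment with aromatisation of ring D, and A1 carries a tertiary benzyl ether that is hard to remove.
- Comparison: as a ring B construction this is at least as good as the SNAr of the chosen plan. The chosen plan sets against it that it builds ring B early on simple material and then uses the ring B ketone as the handle that creates three stereocentres catalytically.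

Alternative 2: The chromanone C3–C4 bond is cut. A chiral triazolylidene carbene converts the aldehyde of keto aldehyde A5 into its Breslow intermediate, which adds to the ketone on the quaternary dienone carbon and gives the spiro 3-benzyl-3-hydroxychromanone A4.
- Merits: intramolecular aldehyde–ketone benzoin closure to 3-hydroxychroman-4-ones is well established with high enantioselectivity. On this point it is better precedented than the key step chosen here, and it never generates an enolate of a β-aryloxy ketone.
- Weak points: A4 has a CH2 where the furan CH(Ar) carbon must be. Ring C then requires unmasking of one of two diastereotopic methoxy arms and an oxidative benzylic C–O bond formation beside an electron-rich ring A, with two stereocentres left to substrate control. The Breslow intermediate can also add conjugately to the methoxy enone (Stetter pathway), and A5 needs the same hindered aryl ether.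
- Comparison: the chosen plan accepts a less precedented enantio-determining step; in return it forms the furan C–O bond and the two remaining core stereocentres in the same operation, with no oxidation step.

Alternative 3: The carbinol–spiro C–C bond and the aryl–O bond are cut on a flavan-derived quinone A7 that already carries ring E and, on its quinone oxygen, the α-hydroxy ketone tether. The tether enediolate adds to the neighbouring quinone carbonyl (ring C), and the quinol alkoxide displaces the ortho fluoride (ring B), giving the penta-O-benzyl target A6, which is identical with 25.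
- Merits: it is the most convergent plan, the pyran is made on an aromatic flavan where its regiochemistry is unambiguous, and the product is one step from the target. In these respects it is better than the chosen plan.
- Weak points: the tether enolate has the quinone-bound oxygen in the β-position and should eliminate it. Enolate and quinone sit in one molecule (electron transfer), both new quaternary centres depend on substrate control alone, and A7 itself needs an enantiopure cis-flavan-3-ol quinone and an enantiopure tether.
- Comparison: the chosen plan has a weaker pyran closure (an ambident trione enol) and a longer endgame. It sets against this catalyst control of absolute configuration from a racemic precursor made in five steps, and an SNAr that takes place early on simple material.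

Key step: step 6

Assumption: the (S,S)-ligand is written in step 6; the sense of induction on this new donor class has to be fixed by a first run, and the (R,R)-ligand is used if it is opposite.
Assumption: compounds 1, 2, 7, 11, 15 and 16 are bought.

## Route

Step 1
Reactants: 1 2',4',6'-trifluoroacetophenone; 2 benzyl alcohol (two equivalents)
Product: 3 1-[2,4-bis(benzyloxy)-6-fluorophenyl]ethan-1-one
Conditions: BnOH (2.1 equiv), NaH (2.1 equiv), DMF, 0→23 °C
Reagents that add atoms: benzyl alcohol (the second equivalent of 2), OCc1ccccc1
Why: Twofold SNAr by sodium benzyl oxide, which consumes two equivalents of 2 and releases two fluorides; in a dipolar aprotic solvent the fluoride para to the acetyl group should go first and then one ortho fluoride, and the para- and ortho-monoethers both converge on 3. The third fluoride is deactivated by two alkoxy donors, and any 2,6-bis(benzyloxy)-4-fluoro isomer is removed by crystallisation.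

Step 2
Reactants: 3 1-[2,4-bis(benzyloxy)-6-fluorophenyl]ethan-1-one
Product: 4 {[1-(2,4-bis(benzyloxy)-6-fluorophenyl)ethenyl]oxy}triisopropylsilane
Conditions: i-Pr3SiOTf, Et3N, CH2Cl2, 0→23 °C
Reagents that add atoms: triisopropylsilyl trifluoromethanesulfonate, CC(C)[Si](OS(=O)(=O)C(F)(F)F)(C(C)C)C(C)C
Why: Soft enolisation of a methyl ketone gives the only possible silyl enol ether; the bulky silyl group is chosen so that it does not migrate between oxygens in step 4.

Step 3
Reactants: 4 {[1-(2,4-bis(benzyloxy)-6-fluorophenyl)ethenyl]oxy}triisopropylsilane
Product: 6 1-[2,4-bis(benzyloxy)-6-fluorophenyl]-2-(triisopropylsilyloxy)ethan-1-one, via silyloxy epoxide 5 (not isolated)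
Conditions: mCPBA, CH2Cl2, −20→0 °C
Reagents that add atoms: 3-chloroperoxybenzoic acid, O=C(OO)c1cccc(Cl)c1
Why: Rubottom oxidation: the enol ether is epoxidised far faster than the arene, and ring opening with 1,4-silyl shift delivers the α-silyloxy ketone directly.

Step 4
Reactants: 6 1-[2,4-bis(benzyloxy)-6-fluorophenyl]-2-(triisopropylsilyloxy)ethan-1-one; 7 2,6-dimethoxy-1,4-benzoquinone
Product: 9 rac-5,7-bis(benzyloxy)-2',6'-dimethoxy-3-(triisopropylsilyloxy)spiro[chromane-2,1'-cyclohexa[2,5]diene]-4,4'-dione, via lithium quinolate 8 (not isolated)
Conditions: LiN(SiMe3)2, THF, −78 °C; 7; then DMPU, −78→23 °C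
Reagents that add atoms: none
Why: The lithium enolate should add 1,2 to the quinone carbonyl flanked by the two methoxy-bearing carbons, since the other carbonyl is a doubly vinylogous ester; the tertiary alkoxide 8 then displaces the fluoride ortho to the ketone (intramolecular SNAr, six-membered ring), which removes it from the aldol equilibrium. The single stereocentre is racemic and is erased in step 6.

Step 5
Reactants: 9 rac-5,7-bis(benzyloxy)-2',6'-dimethoxy-3-(triisopropylsilyloxy)spiro[chromane-2,1'-cyclohexa[2,5]diene]-4,4'-dione
Product: 10 rac-5,7-bis(benzyloxy)-3-hydroxy-2',6'-dimethoxyspiro[chromane-2,1'-cyclohexa[2,5]diene]-4,4'-dione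
Conditions: HF·pyridine, pyridine, THF, 0→23 °C
Reagents that add atoms: none
Why: Fluoride desilylation of an α-keto silyl ether under buffered, non-basic conditions; no enolate forms, so the ring aryloxide cannot be eliminated and the methyl vinylogous esters are not hydrolysed.

Step 6
Reactants: 10 rac-5,7-bis(benzyloxy)-3-hydroxy-2',6'-dimethoxyspiro[chromane-2,1'-cyclohexa[2,5]diene]-4,4'-dione; 11 4-(benzyloxy)benzaldehyde
Product: 13 tri-O-benzyl methoxy-enone tetracycle (furan CH S; carbinol C R; spiro C R), via zinc aldolate 12 (not isolated)
Conditions: Et2Zn (40 mol %), 2,6-bis{[(S)-2-(hydroxydiphenylmethyl)pyrrolidin-1-yl]methyl}-4-methylphenol (20 mol %), 4 Å MS, THF, 0→23 °C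
Reagents that add atoms: none
Why: Proposed new method: Et2Zn and the bis(prolinol)phenol ligand form a dinuclear zinc complex that deprotonates the α-hydroxy ketone of 10 to a bridged zinc enediolate, so both enantiomers of 10 converge; the closest known reactions are dinuclear-zinc direct aldol additions of α-hydroxy aryl ketones to aldehydes (including α-substituted donors that give tetrasubstituted carbinols) and alkoxide addition–elimination on β-alkoxy enones, whereas a cyclic, fully substituted enediolate next to a quaternary carbon and the coupled ring closure have no precedent. Aldol addition to zinc-bound 11 forms the carbinol–CH(Ar) bond and the zinc aldolate 12. The benzylic alkoxide of 12 can reach only the methoxy enone arm on its own face of ring B and closes ring C by 5-exo-trig conjugate addition, after which the dienolate expels methoxide and the dienone is restored. The carbinol configuration is set by the catalyst, which selects the enediolate face. The spiro carbon becomes stereogenic only in the ring closure, and its configuration follows from the cis fusion of rings B and C. The furan CH(Ar) centre is set under Curtin–Hammett conditions: the aldol step is reversible, the cyclisation is not, and the aldolate that places the aryl group on the convex face should close faster. The step needs aldol addition to outrun β-elimination of the ring aryloxide from the enediolate, which would aromatise ring D; the covalent chelated zinc enediolate, the ring C–O bond lying close to the nodal plane of the enediolate, and the irreversible trapping by ring closure should secure this.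

Step 7
Reactants: 13 tri-O-benzyl methoxy-enone tetracycle
Product: 14 tri-O-benzyl vinylogous acid (ring D enol OH in place of OMe; core stereocentres as in 13)
Conditions: 1 M HCl, THF, 23 °C
Reagents that add atoms: water, O
Why: Acid hydrolysis of a methyl vinylogous ester through the hemiketal; the cyclic enol ether of ring C recloses if it opens, so only the methoxy arm is lost, and the furan benzylic C–O bond is protected from ionisation by the electron-poor neighbouring carbinol carbon.

Step 8
Reactants: 15 (R)-4-benzyloxazolidin-2-one; 16 (benzyloxy)acetyl chloride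
Product: 17 (R)-4-benzyl-3-[(benzyloxy)acetyl]oxazolidin-2-one
Conditions: n-BuLi, THF, −78 °C; then 16, −78→0 °C
Reagents that add atoms: none
Why: N-Acylation of the lithiated oxazolidinone, the standard entry to glycolate imides.

Step 9
Reactants: 17 (R)-4-benzyl-3-[(benzyloxy)acetyl]oxazolidin-2-one; 11 4-(benzyloxy)benzaldehyde
Product: 18 (R)-4-benzyl-3-{(2R,3S)-2-(benzyloxy)-3-[4-(benzyloxy)phenyl]-3-hydroxypropanoyl}oxazolidin-2-one
Conditions: n-Bu2BOTf, i-Pr2NEt, CH2Cl2, −78 °C; 11, −78→0 °C; then H2O2, pH 7 buffer, MeOH
Reagents that add atoms: none
Why: Evans syn glycolate aldol: the Z boron enolate reacts through a Zimmerman–Traxler transition state on the face left open by the auxiliary, which sets both centres as (2R,3S) and leaves the two oxygens differentiated.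

Step 10
Reactants: 18 (R)-4-benzyl-3-{(2R,3S)-2-(benzyloxy)-3-[4-(benzyloxy)phenyl]-3-hydroxypropanoyl}oxazolidin-2-one
Product: 19 (2R,3S)-2-(benzyloxy)-3-[4-(benzyloxy)phenyl]-3-hydroxy-N-methoxy-N-methylpropanamide
Conditions: MeNH(OMe)·HCl, AlMe3, CH2Cl2, 0 °C
Reagents that add atoms: N,O-dimethylhydroxylamine hydrochloride, CNOC.Cl
Why: Aluminium amide transamination of the imide, assisted by the free β-hydroxyl; the auxiliary is recovered and no stereocentre is touched.

Step 11
Reactants: 19 (2R,3S)-2-(benzyloxy)-3-[4-(benzyloxy)phenyl]-3-hydroxy-N-methoxy-N-methylpropanamide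
Product: 20 (2R,3S)-2-(benzyloxy)-3-[4-(benzyloxy)phenyl]-N-methoxy-N-methyl-3-(triethylsilyloxy)propanamide
Conditions: Et3SiCl, imidazole, DMF, 0 °C
Reagents that add atoms: chlorotriethylsilane, CC[Si](Cl)(CC)CC
Why: Silylation of the secondary benzylic alcohol; the triethylsilyl group blocks retro-aldol and dehydration of the aldehyde and is removed by buffered fluoride in step 14.

Step 12
Reactants: 20 (2R,3S)-2-(benzyloxy)-3-[4-(benzyloxy)phenyl]-N-methoxy-N-methyl-3-(triethylsilyloxy)propanamide
Product: 21 (2R,3S)-2-(benzyloxy)-3-[4-(benzyloxy)phenyl]-3-(triethylsilyloxy)propanal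
Conditions: i-Bu2AlH, THF, −78 °C
Reagents that add atoms: none
Why: Reduction of a Weinreb amide stops at the chelated hemiaminal and gives the aldehyde on work-up; 21 is used at once to avoid α-epimerisation.

Step 13
Reactants: 14 tri-O-benzyl vinylogous acid; 21 (2R,3S)-2-(benzyloxy)-3-[4-(benzyloxy)phenyl]-3-(triethylsilyloxy)propanal
Product: 23 C-alkylated vinylogous acid (ring D α-carbon bearing the CH2–CH(OBn)–CH(OSiEt3)Ar chain), via alkylidene trione 22 (not isolated)
Conditions: Hantzsch ester (diethyl 2,6-dimethyl-1,4-dihydropyridine-3,5-dicarboxylate), L-proline (20 mol %), CH2Cl2, 23 °C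
Reagents that add atoms: none
Why: Three-component reductive alkylation of a cyclic 1,3-dione-type enol: Knoevenagel condensation at the only dione carbon, then conjugate hydride transfer from the dihydropyridine, which is fast enough to prevent bis-addition; the stereocentres of 21 are not involved.

Step 14
Reactants: 23 C-alkylated vinylogous acid
Product: 25 penta-O-benzyl target (furan CH S; carbinol C R; spiro C S; ring E 2S,3S), via hydroxy enol 24 (not isolated)
Conditions: HF·pyridine, pyridine, THF, 0 °C; then pyridinium p-toluenesulfonate, 4 Å MS, PhMe, 40 °C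
Reagents that add atoms: none
Why: Desilylation, then acid-catalysed vinylogous esterification: the benzylic hydroxyl adds to the ring D carbonyl carbon next to the spiro carbon (6-exo-trig hemiketal) and water is lost. No bond at the benzylic carbon is broken, so the syn chain becomes the cis (2S,3S) pair. The cross-conjugated dienone, in which one carbonyl is stabilised by both ether oxygens, is expected to be the thermodynamic product of this reversible closure.

Step 15
Reactants: 25 penta-O-benzyl target
Product: 26 target compound CNP0170480.5
Conditions: H2 (1 atm), Pd(OH)2/C, THF–MeOH, 23 °C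
Reagents that add atoms: none
Why: Hydrogenolysis of four aryl benzyl ethers and one alkyl benzyl ether under neutral conditions, as used for perbenzylated flavan-3-ols, whose hindered cyclic benzylic C–O bonds survive; the electron-rich tri- and tetrasubstituted dienone alkenes should resist hydrogenation.

## Compound list

1 | 2',4',6'-trifluoroacetophenone | CC(=O)c1c(F)cc(F)cc1F | starting material
2 | benzyl alcohol | OCc1ccccc1 | starting material
3 | 1-[2,4-bis(benzyloxy)-6-fluorophenyl]ethan-1-one | CC(=O)c1c(F)cc(OCc2ccccc2)cc1OCc1ccccc1 | intermediate
4 | {[1-(2,4-bis(benzyloxy)-6-fluorophenyl)ethenyl]oxy}triisopropylsilane | C=C(O[Si](C(C)C)(C(C)C)C(C)C)c1c(F)cc(OCc2ccccc2)cc1OCc1ccccc1 | intermediate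
5 | 2-[2,4-bis(benzyloxy)-6-fluorophenyl]-2-(triisopropylsilyloxy)oxirane | CC(C)[Si](OC1(CO1)c1c(F)cc(OCc2ccccc2)cc1OCc1ccccc1)(C(C)C)C(C)C | intermediate (not isolated)
6 | 1-[2,4-bis(benzyloxy)-6-fluorophenyl]-2-(triisopropylsilyloxy)ethan-1-one | O=C(CO[Si](C(C)C)(C(C)C)C(C)C)c1c(F)cc(OCc2ccccc2)cc1OCc1ccccc1 | intermediate
7 | 2,6-dimethoxy-1,4-benzoquinone | COC1=CC(=O)C=C(OC)C1=O | starting material
8 | lithium salt of rac-4-{2-[2,4-bis(benzyloxy)-6-fluorophenyl]-2-oxo-1-(triisopropylsilyloxy)ethyl}-4-hydroxy-3,5-dimethoxycyclohexa-2,5-dien-1-one | [Li+].[O-]C1(C(O[Si](C(C)C)(C(C)C)C(C)C)C(=O)c2c(F)cc(OCc3ccccc3)cc2OCc2ccccc2)C(OC)=CC(=O)C=C1OC | intermediate (not isolated)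
9 | rac-5,7-bis(benzyloxy)-2',6'-dimethoxy-3-(triisopropylsilyloxy)spiro[chromane-2,1'-cyclohexa[2,5]diene]-4,4'-dione | O=C1C=C(OC)C2(Oc3cc(OCc4ccccc4)cc(OCc4ccccc4)c3C(=O)C2O[Si](C(C)C)(C(C)C)C(C)C)C(OC)=C1 | intermediate
10 | rac-5,7-bis(benzyloxy)-3-hydroxy-2',6'-dimethoxyspiro[chromane-2,1'-cyclohexa[2,5]diene]-4,4'-dione | O=C1C=C(OC)C2(Oc3cc(OCc4ccccc4)cc(OCc4ccccc4)c3C(=O)C2O)C(OC)=C1 | intermediate
11 | 4-(benzyloxy)benzaldehyde | O=Cc1ccc(OCc2ccccc2)cc1 | starting material
12 | zinc aldolate, drawn as the diol: (3R)-5,7-bis(benzyloxy)-3-{(S)-[4-(benzyloxy)phenyl](hydroxy)methyl}-3-hydroxy-2',6'-dimethoxyspiro[chromane-2,1'-cyclohexa[2,5]diene]-4,4'-dione | O=C1C=C(OC)C2(Oc3cc(OCc4ccccc4)cc(OCc4ccccc4)c3C(=O)[C@@]2(O)[C@@H](O)c2ccc(OCc3ccccc3)cc2)C(OC)=C1 | intermediate (not isolated)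
13 | tri-O-benzyl methoxy-enone tetracycle: 5,7-bis(benzyloxy)-3-hydroxychroman-4-one spiro-linked at C2 to a cyclohexadienone, with ring C closed from C3 through OCH(4-benzyloxyphenyl) to one dienone β-carbon and OMe on the other; furan CH S, carbinol C R, spiro C R | O=C1C=C2O[C@@H](c3ccc(OCc5ccccc5)cc3)[C@]3(O)C(=O)c4c(OCc5ccccc5)cc(OCc5ccccc5)cc4O[C@]23C(OC)=C1 | intermediate
14 | tri-O-benzyl vinylogous acid: as 13 with enol OH in place of OMe, same spatial arrangement | O=C1C=C2O[C@@H](c3ccc(OCc5ccccc5)cc3)[C@]3(O)C(=O)c4c(OCc5ccccc5)cc(OCc5ccccc5)cc4O[C@]23C(O)=C1 | intermediate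
15 | (R)-4-benzyloxazolidin-2-one | O=C1N[C@H](Cc2ccccc2)CO1 | starting material
16 | (benzyloxy)acetyl chloride | O=C(Cl)COCc1ccccc1 | starting material
17 | (R)-4-benzyl-3-[(benzyloxy)acetyl]oxazolidin-2-one | O=C1OC[C@@H](Cc2ccccc2)N1C(=O)COCc1ccccc1 | intermediate
18 | (R)-4-benzyl-3-{(2R,3S)-2-(benzyloxy)-3-[4-(benzyloxy)phenyl]-3-hydroxypropanoyl}oxazolidin-2-one | O=C1OC[C@@H](Cc2ccccc2)N1C(=O)[C@H](OCc1ccccc1)[C@@H](O)c1ccc(OCc2ccccc2)cc1 | intermediate
19 | (2R,3S)-2-(benzyloxy)-3-[4-(benzyloxy)phenyl]-3-hydroxy-N-methoxy-N-methylpropanamide | CON(C)C(=O)[C@H](OCc1ccccc1)[C@@H](O)c1ccc(OCc2ccccc2)cc1 | intermediate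
20 | (2R,3S)-2-(benzyloxy)-3-[4-(benzyloxy)phenyl]-N-methoxy-N-methyl-3-(triethylsilyloxy)propanamide | CON(C)C(=O)[C@H](OCc1ccccc1)[C@@H](O[Si](CC)(CC)CC)c1ccc(OCc2ccccc2)cc1 | intermediate
21 | (2R,3S)-2-(benzyloxy)-3-[4-(benzyloxy)phenyl]-3-(triethylsilyloxy)propanal | O=C[C@H](OCc1ccccc1)[C@@H](O[Si](CC)(CC)CC)c1ccc(OCc2ccccc2)cc1 | intermediate
22 | alkylidene trione: Knoevenagel adduct of 14 and 21 at the ring D α-carbon, alkene geometry not defined | O=C1C=C2O[C@@H](c3ccc(OCc5ccccc5)cc3)[C@]3(O)C(=O)c4c(OCc5ccccc5)cc(OCc5ccccc5)cc4O[C@]23C(=O)C1=C[C@H](OCc1ccccc1)[C@@H](O[Si](CC)(CC)CC)c1ccc(OCc2ccccc2)cc1 | intermediate (not isolated)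
23 | C-alkylated vinylogous acid: 14 carrying on the ring D α-carbon the chain CH2–CH(OBn)–CH(OSiEt3)(4-benzyloxyphenyl), side chain syn | O=C1C=C2O[C@@H](c3ccc(OCc5ccccc5)cc3)[C@]3(O)C(=O)c4c(OCc5ccccc5)cc(OCc5ccccc5)cc4O[C@]23C(O)=C1C[C@H](OCc1ccccc1)[C@@H](O[Si](CC)(CC)CC)c1ccc(OCc2ccccc2)cc1 | intermediate
24 | hydroxy enol: 23 without the triethylsilyl group | O=C1C=C2O[C@@H](c3ccc(OCc5ccccc5)cc3)[C@]3(O)C(=O)c4c(OCc5ccccc5)cc(OCc5ccccc5)cc4O[C@]23C(O)=C1C[C@H](OCc1ccccc1)[C@@H](O)c1ccc(OCc2ccccc2)cc1 | intermediate (not isolated)
25 | penta-O-benzyl target: furan CH S, carbinol C R, spiro C S, ring E 2S,3S | O=C1C=C2O[C@@H](c3ccc(OCc5ccccc5)cc3)[C@]3(O)C(=O)c4c(OCc5ccccc5)cc(OCc5ccccc5)cc4O[C@]23C2=C1C[C@H](OCc1ccccc1)[C@H](c1ccc(OCc3ccccc3)cc1)O2 | intermediate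
26 | CNP0170480.5: furan CH S, carbinol C R, spiro C S, ring E 2S,3S | O=C1C=C2O[C@@H](c3ccc(O)cc3)[C@]3(O)C(=O)c4c(O)cc(O)cc4O[C@]23C2=C1C[C@H](O)[C@H](c1ccc(O)cc1)O2 | target

## Step count and least certain steps

Total: 15 steps. Longest linear sequence: 10 steps (steps 1–7 and 13–15); the aldehyde branch (steps 8–12) joins at step 13.

**Step 6 (key step, proposed new method).** The most likely failure is β-elimination of the ring aryloxide from the enediolate, which opens ring B and aromatises ring D to a diaryl 1,2-diketone and is strongly downhill. The second is slow or unselective addition at the congested, fully substituted enediolate carbon. The fallback uses known chemistry, sets out from 10 and returns at 13. Me3SiOTf and Et3N convert 10 into the bis(trimethylsilyl) enediol ether F1 without a free enediolate. A Mukaiyama aldol addition of F1 to 11 (BF3·OEt2, CH2Cl2, −78 °C) and aqueous work-up give the racemic aldol adduct F2. Catalytic camphorsulfonic acid closes ring C by vinylogous transesterification to the racemic tetracycle F3, the epimer at the furan carbon is removed by chromatography, and the enantiomers are separated on a chiral stationary phase to give 13.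

**Step 4.** The quinol alkoxide may revert before the slow SNAr on the electron-rich fluoroarene, and the liberated enolate can then transfer an electron to the quinone or add to it conjugately. The fallback sets out from 6 and returns at 9. The quinone is replaced by its monoketal 2,4,4,6-tetramethoxycyclohexa-2,5-dien-1-one F4, made from commercial 2,4,6-trimethoxyphenol with PhI(OAc)2 in methanol. F4 has only the wanted carbonyl and is no oxidant, so the lithium enolate of 6 can add and the alkoxide can close by SNAr on warming to the spiro ketal F5. Dilute aqueous oxalic acid in THF then hydrolyses the ketal to 9.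

**Step 14.** The hydroxyl may close onto the other ring D carbonyl carbon (the one between the two CH/C carbons), giving the linearly conjugated isomer, or the para-benzyloxybenzylic carbinol may ionise under acid and lose the cis relationship. The fallback sets out from 23 and returns at 25. Me3SiCHN2 in toluene–methanol O-methylates 23, and the isomer with OMe on the carbon next to the spiro carbon, the methyl vinylogous ester F6, is isolated. Buffered HF·pyridine gives the alcohol F7, and Cs2CO3 in MeCN closes ring E by 6-endo-trig addition–elimination with loss of methoxide. The regiochemistry is fixed by the position of the methoxy group and the benzylic carbon is untouched.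

**Step 7.** The acid may also ionise the furan benzylic C–O bond, which would lead to epimerisation or a semipinacol shift of the neighbouring α-ketol. The fallback goes from 13 to 14 by SN2 demethylation at the methyl carbon with LiCl in DMF at 80 °C, followed by mild acidification; no acid touches the core and no new compound is made (F0).

**Step 15.** Hydrogenolysis may cut the two cyclic benzylic C–O bonds, which are benzylic ethers of vinylogous acids, or saturate a dienone alkene during the slower cleavage of the alkyl benzyl ether. The fallback goes from 25 to 26 with BCl3 and pentamethylbenzene as cation scavenger in CH2Cl2 at −78 °C, a Lewis-acid cleavage without hydrogen or metal surface; no new compound is made (F0).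

## Further compounds

F1 | step 6 | 5,7-bis(benzyloxy)-2',6'-dimethoxy-3,4-bis(trimethylsilyloxy)spiro[chromene-2,1'-cyclohexa[2,5]dien]-4'-one | O=C1C=C(OC)C2(Oc3cc(OCc4ccccc4)cc(OCc4ccccc4)c3C(O[Si](C)(C)C)=C2O[Si](C)(C)C)C(OC)=C1
F2 | step 6 | racemic aldol adduct (racemate of 12; relative configuration shown) | O=C1C=C(OC)C2(Oc3cc(OCc4ccccc4)cc(OCc4ccccc4)c3C(=O)[C@@]2(O)[C@@H](O)c2ccc(OCc3ccccc3)cc2)C(OC)=C1
F3 | step 6 | racemic tetracycle (racemate of 13; relative configuration shown) | O=C1C=C2O[C@@H](c3ccc(OCc5ccccc5)cc3)[C@]3(O)C(=O)c4c(OCc5ccccc5)cc(OCc5ccccc5)cc4O[C@]23C(OC)=C1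
F4 | step 4 | 2,4,4,6-tetramethoxycyclohexa-2,5-dien-1-one | COC1=CC(OC)(OC)C=C(OC)C1=O
F5 | step 4 | rac-5,7-bis(benzyloxy)-2',4',4',6'-tetramethoxy-3-(triisopropylsilyloxy)spiro[chromane-2,1'-cyclohexa[2,5]dien]-4-one | COC1=CC(OC)(OC)C=C(OC)C12Oc1cc(OCc3ccccc3)cc(OCc3ccccc3)c1C(=O)C2O[Si](C(C)C)(C(C)C)C(C)C
F6 | step 14 | methyl vinylogous ester of 23 (OMe on the ring D carbon next to the spiro carbon) | O=C1C=C2O[C@@H](c3ccc(OCc5ccccc5)cc3)[C@]3(O)C(=O)c4c(OCc5ccccc5)cc(OCc5ccccc5)cc4O[C@]23C(OC)=C1C[C@H](OCc1ccccc1)[C@@H](O[Si](CC)(CC)CC)c1ccc(OCc2ccccc2)cc1
F7 | step 14 | alcohol from F6 (triethylsilyl group removed) | O=C1C=C2O[C@@H](c3ccc(OCc5ccccc5)cc3)[C@]3(O)C(=O)c4c(OCc5ccccc5)cc(OCc5ccccc5)cc4O[C@]23C(OC)=C1C[C@H](OCc1ccccc1)[C@@H](O)c1ccc(OCc2ccccc2)cc1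
F0 | step 7 | none | none
F0 | step 15 | none | none
A1 | alternative 1 | hexa-O-benzyl target | O=C1C=C2O[C@@H](c3ccc(OCc5ccccc5)cc3)[C@]3(OCc5ccccc5)C(=O)c4c(OCc5ccccc5)cc(OCc5ccccc5)cc4O[C@]23C2=C1C[C@H](OCc1ccccc1)[C@H](c1ccc(OCc3ccccc3)cc1)O2
A2 | alternative 1 | 3,5-bis(benzyloxy)benzyne | C1#CC(OCc2ccccc2)=CC(OCc2ccccc2)=C1
A3 | alternative 1 | quinol methyl ester holding rings C, D and E (tertiary quinol OH on the future spiro carbon; OBn and CO2Me on the future carbinol carbon) | O=C1C=C2O[C@@H](c3ccc(OCc4ccccc4)cc3)[C@](OCc3ccccc3)(C(=O)OC)[C@@]2(O)C2=C1C[C@H](OCc1ccccc1)[C@H](c1ccc(OCc3ccccc3)cc1)O2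
A4 | alternative 2 | spiro 3-[4-(benzyloxy)benzyl]-5,7-bis(benzyloxy)-3-hydroxy-2',6'-dimethoxychromanone dienone | O=C1C=C(OC)C2(Oc3cc(OCc4ccccc4)cc(OCc4ccccc4)c3C(=O)[C@@]2(O)Cc2ccc(OCc3ccccc3)cc2)C(OC)=C1
A5 | alternative 2 | keto aldehyde: 2,4-bis(benzyloxy)-6-({1-[2-(4-benzyloxyphenyl)acetyl]-2,6-dimethoxy-4-oxocyclohexa-2,5-dien-1-yl}oxy)benzaldehyde | O=Cc1c(OCc2ccccc2)cc(OCc2ccccc2)cc1OC1(C(=O)Cc2ccc(OCc3ccccc3)cc2)C(OC)=CC(=O)C=C1OC
A6 | alternative 3 | penta-O-benzyl target (identical with 25) | O=C1C=C2O[C@@H](c3ccc(OCc5ccccc5)cc3)[C@]3(O)C(=O)c4c(OCc5ccccc5)cc(OCc5ccccc5)cc4O[C@]23C2=C1C[C@H](OCc1ccccc1)[C@H](c1ccc(OCc3ccccc3)cc1)O2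
A7 | alternative 3 | flavan-derived quinone with the α-hydroxy ketone tether on the quinone oxygen | O=C1C=C(O[C@@H](c2ccc(OCc3ccccc3)cc2)C(O)C(=O)c2c(F)cc(OCc3ccccc3)cc2OCc2ccccc2)C(=O)C2=C1C[C@H](OCc1ccccc1)[C@H](c1ccc(OCc3ccccc3)cc1)O2
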